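In the flavonol, ring C takes C4a, C8a and O1 from a phenol (ring A). Only the carbonyl carbon C4 and the C3–C2 unit bearing ring B have to be added. The route uses this feature by forming C4a–C4, C4–C3 and O1–C2 in one palladium-catalysed operation from an ortho-iodophenol, carbon monoxide and 4-ethynylanisole. The ynone closes to the chromen-4-one in the same flask, under mildly basic conditions that leave the benzylic centre on C8 untouched. The precursor is an (R)-1,1-diarylethane whose ring A bears OH (future O1), iodine (C4a), OBn (C5) and OMe (C7). Its stereocentre comes from asymmetric hydrogenation and its iodine from direct ortho-iodination. C3 hydroxylation and hydrogenolysis finish the synthesis.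

Key step: step 6

Assumption: the sense of induction in step 4 cannot be predicted for this doubly ortho-substituted styrene, so the ligand antipode that leads to 8 is to be established by a test reaction. Both antipodes are sold, and the configuration should be secured by anomalous-dispersion X-ray analysis of the iodophenol of step 5 before material is carried on.

Step 1
Reactants: 1 2',4',6'-trihydroxyacetophenone
Product: 2 4'-benzyloxy-2',6'-dihydroxyacetophenone
Conditions: BnBr (1.0 equiv), K2CO3 (1.0 equiv), DMF, 0 °C to rt
Reagents that add atoms: benzyl bromide, BrCc1ccccc1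
Why: Williamson etherification with one equivalent of weak base picks the C4' hydroxyl, which is the most acidic and the only one not hydrogen-bonded to the acetyl oxygen, and the limiting amount of benzyl bromide holds back a second alkylation.

Step 2
Reactants: 2 4'-benzyloxy-2',6'-dihydroxyacetophenone
Product: 3 4'-benzyloxy-2'-hydroxy-6'-methoxyacetophenone
Conditions: MeI (1.1 equiv), K2CO3 (1.2 equiv), acetone, reflux
Reagents that add atoms: iodomethane, CI
Why: Williamson etherification of one of two equivalent hydroxyls stops at the monoether, because the last hydroxyl is then locked in a strong hydrogen bond to the carbonyl group and resists carbonate-mediated alkylation.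

Step 3
Reactants: 3 4'-benzyloxy-2'-hydroxy-6'-methoxyacetophenone, 4 1-benzyloxy-4-bromobenzene
Product: 7 5-benzyloxy-2-[1-(4-benzyloxyphenyl)ethenyl]-3-methoxyphenol, via arylmagnesium bromide 5 (not isolated), via tertiary carbinol 6 (not isolated)
Conditions: 4 (3.5 equiv), Mg, THF, reflux; then 3, LaCl3·2LiCl (30 mol %), THF, 0 °C to rt; sat. aq NH4Cl; PPTS (5 mol %), CH2Cl2, rt
Reagents that add atoms: none
Why: Grignard addition followed by acid-catalysed E1 dehydration, in which the first equivalent forms a magnesium phenoxide that chelates the acetyl oxygen and keeps the carbonyl in the ring plane with both faces open, the lanthanum salt favours 1,2-addition over enolisation, and the doubly benzylic, oxygen-stabilised carbinol loses water under very mild acid to give the only possible alkene.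

Step 4
Reactants: 7 5-benzyloxy-2-[1-(4-benzyloxyphenyl)ethenyl]-3-methoxyphenol
Product: 8 (R)-5-benzyloxy-2-[1-(4-benzyloxyphenyl)ethyl]-3-methoxyphenol
Conditions: [Rh(cod)2]BF4 (2 mol %), the Josiphos ligand 1-[2-(diphenylphosphino)ferrocenyl]ethyl-di-tert-butylphosphine (2.2 mol %, enantiomer giving the (R)-diarylethane), K2CO3 (10 mol %), H2 (20 bar), MeOH–CH2Cl2, 25 °C
Reagents that add atoms: none
Why: Hydroxyl-directed asymmetric hydrogenation of a 2-(1-arylvinyl)phenol, a known substrate class for cationic bisphosphine complexes of monovalent rhodium, should set the R centre because two-point binding through the phenol oxygen and the alkene, aided by the twist that the two ortho substituents impose on ring A, fixes the face that receives hydrogen, while the homogeneous catalyst leaves both benzyl ethers intact.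

Step 5
Reactants: 8 (R)-5-benzyloxy-2-[1-(4-benzyloxyphenyl)ethyl]-3-methoxyphenol
Product: 9 (R)-3-benzyloxy-6-[1-(4-benzyloxyphenyl)ethyl]-2-iodo-5-methoxyphenol
Conditions: NIS (1.0 equiv), CH2Cl2, −20 to 0 °C, dark
Reagents that add atoms: N-iodosuccinimide, O=C1CCC(=O)N1I
Why: Electrophilic aromatic iodination of a phenol should go to the position between OH and OBn, since ring A is far more activated than the other arenes, the small hydroxyl can hydrogen-bond to the reagent in a non-polar solvent, and the alternative site between OBn and OMe is shielded by the methoxy methyl group that the neighbouring side chain forces towards it, and the step needs no organolithium base that could attack the benzyl ethers or the diarylmethine proton.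

Step 6
Reactants: 9 (R)-3-benzyloxy-6-[1-(4-benzyloxyphenyl)ethyl]-2-iodo-5-methoxyphenol, 10 carbon monoxide, 11 4-ethynylanisole (1.5 equiv)
Product: 14 (R)-5-benzyloxy-8-[1-(4-benzyloxyphenyl)ethyl]-7-methoxy-2-(4-methoxyphenyl)chromen-4-one, via hydroxyaryl ynone 12 (not isolated), via diethylamino enone 13 (not isolated)
Conditions: PdCl2(PPh3)2 (5 mol %), CO (10 bar), Et2NH, 100 °C, autoclave, no copper salt
Reagents that add atoms: none
Why: The precatalyst is reduced in the amine to zerovalent palladium, which adds oxidatively to the C4a–I bond; migration of the aryl group onto coordinated CO then gives an aroyl complex of divalent palladium that takes up the amine-deprotonated alkyne and releases ynone 12 by reductive elimination. Conjugate addition of diethylamine turns 12 into the β-amino enone 13, whose C2 is attacked by the adjacent phenol with expulsion of the amine, so ring C closes in a 6-endo sense (O1–C2) and the 5-exo attack at C3 is bypassed. The closest known reaction type is the palladium-catalysed carbonylative Sonogashira annulation of 2-iodophenols with terminal arylalkynes to flavones. No stereocentre is created, and the centre on C8 meets only a secondary amine at 100 °C, far from what would deprotonate or ionise it. Three selectivities are needed: (a) the site of acylation, fixed by the iodine; (b) the oxygen that closes the ring, fixed because the only free hydroxyl is ortho to the iodine; and (c) CO uptake before alkynyl transfer, secured by leaving out copper, by CO pressure and by the fast migration of an electron-rich, crowded aryl group, whose hindered aroyl complex is also slow to be cleaved by the amine.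

Step 7
Reactants: 14 (R)-5-benzyloxy-8-[1-(4-benzyloxyphenyl)ethyl]-7-methoxy-2-(4-methoxyphenyl)chromen-4-one
Product: 16 (R)-5-benzyloxy-8-[1-(4-benzyloxyphenyl)ethyl]-3-hydroxy-7-methoxy-2-(4-methoxyphenyl)chromen-4-one, via flavone epoxide 15 (not isolated)
Conditions: DMDO (acetone solution, 3 equiv), CH2Cl2, 0 °C; then p-TsOH·H2O (10 mol %), CH2Cl2, rt
Reagents that add atoms: dimethyldioxirane, CC1(C)OO1
Why: Dioxirane epoxidation of the C2–C3 double bond, followed by acid-catalysed opening at C2 (cation stabilised by O1 and ring B) and loss of H3, is the established flavone-to-flavonol conversion, it runs neutral at 0 °C where benzyl ethers and the sterically buried diarylmethine C–H are oxidised much more slowly, and the transient epoxide stereocentres disappear when the enone is restored.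

Step 8
Reactants: 16 (R)-5-benzyloxy-8-[1-(4-benzyloxyphenyl)ethyl]-3-hydroxy-7-methoxy-2-(4-methoxyphenyl)chromen-4-one
Product: 17 (R)-3,5-dihydroxy-8-[1-(4-hydroxyphenyl)ethyl]-7-methoxy-2-(4-methoxyphenyl)chromen-4-one
Conditions: H2 (1 atm), Pd/C (10 wt %), EtOAc–MeOH, rt
Reagents that add atoms: none
Why: Heterogeneous hydrogenolysis cleaves the two benzylic C–O bonds at one atmosphere, while the tetrasubstituted conjugated C2–C3 bond, the methyl ethers and the all-carbon diarylmethine, which carries no leaving group, stay as they are.

Compound list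
1 | 2',4',6'-trihydroxyacetophenone | CC(=O)c1c(O)cc(O)cc1O | starting material
2 | 4'-benzyloxy-2',6'-dihydroxyacetophenone | CC(=O)c1c(O)cc(OCc2ccccc2)cc1O | intermediate
3 | 4'-benzyloxy-2'-hydroxy-6'-methoxyacetophenone | CC(=O)c1c(O)cc(OCc2ccccc2)cc1OC | intermediate
4 | 1-benzyloxy-4-bromobenzene | Brc1ccc(OCc2ccccc2)cc1 | starting material
5 | 4-benzyloxyphenylmagnesium bromide | Br[Mg]c1ccc(OCc2ccccc2)cc1 | intermediate
6 | 1-(4-benzyloxy-2-hydroxy-6-methoxyphenyl)-1-(4-benzyloxyphenyl)ethanol (racemic) | CC(O)(c1ccc(OCc2ccccc2)cc1)c1c(O)cc(OCc2ccccc2)cc1OC | intermediate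
7 | 5-benzyloxy-2-[1-(4-benzyloxyphenyl)ethenyl]-3-methoxyphenol | C=C(c1ccc(OCc2ccccc2)cc1)c1c(O)cc(OCc2ccccc2)cc1OC | intermediate
8 | (R)-5-benzyloxy-2-[1-(4-benzyloxyphenyl)ethyl]-3-methoxyphenol | COc1cc(OCc2ccccc2)cc(O)c1[C@H](C)c1ccc(OCc2ccccc2)cc1 | intermediate
9 | (R)-3-benzyloxy-6-[1-(4-benzyloxyphenyl)ethyl]-2-iodo-5-methoxyphenol | COc1cc(OCc2ccccc2)c(I)c(O)c1[C@H](C)c1ccc(OCc2ccccc2)cc1 | intermediate
10 | carbon monoxide | [C-]#[O+] | starting material
11 | 4-ethynylanisole | C#Cc1ccc(OC)cc1 | starting material
12 | (R)-1-{6-benzyloxy-3-[1-(4-benzyloxyphenyl)ethyl]-2-hydroxy-4-methoxyphenyl}-3-(4-methoxyphenyl)prop-2-yn-1-one | COc1ccc(C#CC(=O)c2c(O)c([C@H](C)c3ccc(OCc4ccccc4)cc3)c(OC)cc2OCc2ccccc2)cc1 | intermediate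
13 | (R)-1-{6-benzyloxy-3-[1-(4-benzyloxyphenyl)ethyl]-2-hydroxy-4-methoxyphenyl}-3-(diethylamino)-3-(4-methoxyphenyl)prop-2-en-1-one (alkene geometry equilibrating, not fixed) | CCN(CC)C(=CC(=O)c1c(O)c([C@H](C)c2ccc(OCc3ccccc3)cc2)c(OC)cc1OCc1ccccc1)c1ccc(OC)cc1 | intermediate
14 | (R)-5-benzyloxy-8-[1-(4-benzyloxyphenyl)ethyl]-7-methoxy-2-(4-methoxyphenyl)chromen-4-one | COc1ccc(-c2cc(=O)c3c(OCc4ccccc4)cc(OC)c([C@H](C)c4ccc(OCc5ccccc5)cc4)c3o2)cc1 | intermediate
15 | 2,3-epoxide of 14, 5-benzyloxy-8-[(R)-1-(4-benzyloxyphenyl)ethyl]-2,3-epoxy-7-methoxy-2-(4-methoxyphenyl)chroman-4-one (both epoxide faces) | COc1ccc(C23Oc4c([C@H](C)c5ccc(OCc6ccccc6)cc5)c(OC)cc(OCc5ccccc5)c4C(=O)C2O3)cc1 | intermediate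
16 | (R)-5-benzyloxy-8-[1-(4-benzyloxyphenyl)ethyl]-3-hydroxy-7-methoxy-2-(4-methoxyphenyl)chromen-4-one | COc1ccc(-c2oc3c([C@H](C)c4ccc(OCc5ccccc5)cc4)c(OC)cc(OCc4ccccc4)c3c(=O)c2O)cc1 | intermediate
17 | (R)-3,5-dihydroxy-8-[1-(4-hydroxyphenyl)ethyl]-7-methoxy-2-(4-methoxyphenyl)chromen-4-one (CNP0223021.1) | COc1ccc(-c2oc3c([C@H](C)c4ccc(O)cc4)c(OC)cc(O)c3c(=O)c2O)cc1 | target

Total step count: 8. Longest linear sequence: 8 steps (1 to 17).

Steps most likely to fail

Step 6 (key step).
- What may go wrong: oxidative addition may be slow at an electron-rich C–I bond flanked by two oxygen substituents. The alkynyl group may be transferred before CO is taken up. The amine may cleave the aroyl–palladium intermediate.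
- Fallback: it sets out from 9 and 11, returns at 12 and from there at 14, and uses neither palladium nor CO gas, because C4 is brought in already attached to the alkyne.
- Acyl donor: alkyne 11 is deprotonated (n-BuLi, THF, −78 °C) and acylated with N-methoxy-N-methylcarbamoyl chloride to give N-methoxy-N-methyl-3-(4-methoxyphenyl)prop-2-ynamide F1.
- Nucleophile: iodophenol 9 is deprotonated with MeMgCl in the presence of LiCl. Iodine–magnesium exchange with i-PrMgCl (THF, −20 °C to rt) then gives the chloromagnesium 2-(chloromagnesio)phenoxide F2. This reagent is too weakly basic to touch the diarylmethine.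
- Coupling and closure: addition of F2 to F1 and aqueous quench gives ynone 12, which is isolated this time. Warming 12 with Et2NH in EtOH closes it to 14 by the same addition–elimination path.

Step 4.
- What may go wrong: facial discrimination may be poor if crowding around ring A prevents two-point binding. Turnover may be slow on the hindered 1,1-disubstituted alkene.
- Fallback: it sets out from 7 and returns at 8, replacing metal catalysis by organocatalytic transfer hydrogenation.
- Course: (R)- or (S)-3,3'-bis(2,4,6-triisopropylphenyl)-1,1'-binaphthyl-2,2'-diyl hydrogen phosphate (5 mol %) protonates the alkene terminus of 7. This gives the phosphate-bound ortho-quinone methide 3-benzyloxy-6-[1-(4-benzyloxyphenyl)ethylidene]-5-methoxycyclohexa-2,4-dien-1-one F3.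
- Reduction: diethyl 2,6-dimethyl-1,4-dihydropyridine-3,5-dicarboxylate (Hantzsch ester, CH2Cl2, rt) delivers hydride to one face of F3 and gives 8. The three oxygen substituents of ring A make this ionisation easy, and the acid antipode is chosen as in the main step.

Step 5.
- What may go wrong: iodination may occur at the position para to the hydroxyl, a second iodination may follow, or ipso attack may take place at the carbon that bears the side chain. The site is to be checked by NOE contacts from the remaining ring A proton to both OCH3 and OCH2Ph.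
- Fallback: it sets out from 8 and returns at 9, replacing electrophilic substitution by directed ortho-metalation.
- Protection: phenol 8 is protected (MOMCl, i-Pr2NEt, CH2Cl2) as (R)-5-benzyloxy-2-[1-(4-benzyloxyphenyl)ethyl]-1-methoxy-3-(methoxymethoxy)benzene F4.
- Metalation: the acetal side chain of F4 is forced by the neighbouring diarylethyl group to point towards the wanted position. n-BuLi (THF, −78 to −40 °C, short contact) gives the 4-lithio derivative F5.
- Iodination and deprotection: an iodine quench of F5 gives (R)-1-benzyloxy-4-[1-(4-benzyloxyphenyl)ethyl]-2-iodo-5-methoxy-3-(methoxymethoxy)benzene F6. Dilute HCl in MeOH at rt removes the acetal and gives 9.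

Further compounds
F1 | step 6 | N-methoxy-N-methyl-3-(4-methoxyphenyl)prop-2-ynamide | CON(C)C(=O)C#Cc1ccc(OC)cc1
F2 | step 6 | chloromagnesium (R)-3-benzyloxy-6-[1-(4-benzyloxyphenyl)ethyl]-2-(chloromagnesio)-5-methoxyphenoxide | COc1cc(OCc2ccccc2)c([Mg]Cl)c(O[Mg]Cl)c1[C@H](C)c1ccc(OCc2ccccc2)cc1
F3 | step 4 | 3-benzyloxy-6-[1-(4-benzyloxyphenyl)ethylidene]-5-methoxycyclohexa-2,4-dien-1-one (alkene geometry not fixed) | CC(c1ccc(OCc2ccccc2)cc1)=C1C(=O)C=C(OCc2ccccc2)C=C1OC
F4 | step 5 | (R)-5-benzyloxy-2-[1-(4-benzyloxyphenyl)ethyl]-1-methoxy-3-(methoxymethoxy)benzene | COc1cc(OCc2ccccc2)cc(OCOC)c1[C@H](C)c1ccc(OCc2ccccc2)cc1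
F5 | step 5 | (R)-5-benzyloxy-2-[1-(4-benzyloxyphenyl)ethyl]-4-lithio-1-methoxy-3-(methoxymethoxy)benzene | COc1cc(OCc2ccccc2)c([Li])c(OCOC)c1[C@H](C)c1ccc(OCc2ccccc2)cc1
F6 | step 5 | (R)-1-benzyloxy-4-[1-(4-benzyloxyphenyl)ethyl]-2-iodo-5-methoxy-3-(methoxymethoxy)benzene | COc1cc(OCc2ccccc2)c(I)c(OCOC)c1[C@H](C)c1ccc(OCc2ccccc2)cc1
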